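The target is treated as two p-menthane units and is cut between C10 of ring A (the allylic CH2 of a former limonene isopropenyl group) and C3' of ring B. The key step exploits three features of ring B. C3' sits between the C2' carbinol, which is a latent ketone, and the C4' isopropenyl stereocentre, and C1' is quaternary. One enolate allylation joins two fully functionalised halves and sets C3' trans to C4'. One precursor is an alpha-ketol made from (S)-carvone, used as its dilithio alkoxide-enolate. The other is an allylic bromide made from (1S,2S,4R)-limonene-1,2-diol, which already carries the syn-bromohydrin of ring A as a silyl ether. Ketone reduction and desilylation finish the synthesis.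

Key step: step 7

Remark: p-menthane numbering is used for both rings (C1 methyl carbinol carbon, C2 CHBr or CHOH, C4 ring carbon bearing the three-carbon side chain C8 to C10). Primed numbers belong to ring B, which is viewed with the C4' isopropenyl group on the top face.

Step 1
Reactants: 1 (1S,2S,4R)-limonene-1,2-diol (trans-diaxial diol of (R)-limonene)
Product: 3 (1S,2S,4R)-2-(chloromethanesulfonyloxy)-1-(triethylsilyloxy)-p-menth-8-ene, via hydroxy chloromesylate 2 (not isolated)
Conditions: ClCH2SO2Cl, pyridine, CH2Cl2, 0 °C; then 2,6-lutidine, Et3SiOTf, -40 to 0 °C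
Reagents that add atoms: chloromethanesulfonyl chloride ClCS(=O)(=O)Cl; triethylsilyl trifluoromethanesulfonate CC[Si](CC)(CC)OS(=O)(=O)C(F)(F)F
Why: Chemoselective sulfonylation of the secondary C2 hydroxyl, followed in the same flask by silyl triflate protection of the tertiary C1 hydroxyl, caps the antiperiplanar oxygen before it can close to the epoxide, and no stereocentre is touched.

Step 2
Reactants: 3 (1S,2S,4R)-2-(chloromethanesulfonyloxy)-1-(triethylsilyloxy)-p-menth-8-ene
Product: 4 (1S,2S,4R)-10-chloro-2-(chloromethanesulfonyloxy)-1-(triethylsilyloxy)-p-menth-8-ene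
Conditions: Ca(OCl)2, solid CO2, CH2Cl2/H2O, 0 °C
Reagents that add atoms: calcium hypochlorite Ca(OCl)2 [Ca+2].[O-]Cl.[O-]Cl
Why: In this ene-type allylic chlorination with HOCl made in the flask, the only alkene accepts Cl+ at its CH2 terminus and loses a methyl proton to give the 2-substituted allyl chloride, while the silylated C1 oxygen cannot intercept the cation as a cineole-type ether.

Step 3
Reactants: 4 (1S,2S,4R)-10-chloro-2-(chloromethanesulfonyloxy)-1-(triethylsilyloxy)-p-menth-8-ene
Product: 5 (1S,2R,4R)-2,10-dibromo-1-(triethylsilyloxy)-p-menth-8-ene (ring bromide equatorial and cis to the silyloxy group)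
Conditions: LiBr (excess), 2-butanone, 70 °C
Reagents that add atoms: lithium bromide [Li+].[Br-]
Why: Two SN2 displacements occur (Finkelstein-type exchange at the allylic chloride and sulfonate displacement at C2), and because bromide attacks C2 opposite to the axial chloromesylate, C2 is inverted to the equatorial bromide cis to the C1 oxygen, which is then a poor SN2 and E2 substrate and stays as formed.

Step 4
Reactants: 6 (S)-(+)-carvone
Product: 7 (1S,4S,6S)-1-methyl-4-(prop-1-en-2-yl)-7-oxabicyclo[4.1.0]heptan-2-one (oxirane trans to the isopropenyl group)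
Conditions: 30% H2O2, NaOH (cat.), MeOH, 0 °C
Reagents that add atoms: hydrogen peroxide OO
Why: Weitz-Scheffer nucleophilic epoxidation touches only the enone, and axial attack of hydroperoxide on C6' anti to the C4' isopropenyl group places the oxirane on the bottom face, which sets C1' (oxygen down, methyl up).

Step 5
Reactants: 7 (1S,4S,6S)-1-methyl-4-(prop-1-en-2-yl)-7-oxabicyclo[4.1.0]heptan-2-one
Product: 8 (1S,4S)-p-menth-8-ene-1,2-diol (both C2' epimers carried on together)
Conditions: LiAlH4, THF, 0 °C to reflux; then H2O
Reagents that add atoms: none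
Why: Hydride reduction of the ketone and SN2 opening of the trisubstituted epoxide at its secondary carbon C6' leave the tertiary C1' alcohol with its configuration intact, and the C2' epimer composition is irrelevant because that centre is oxidised next.

Step 6
Reactants: 8 (1S,4S)-p-menth-8-ene-1,2-diol
Product: 9 (2S,5S)-2-hydroxy-2-methyl-5-(prop-1-en-2-yl)cyclohexan-1-one
Conditions: IBX, DMSO, rt
Reagents that add atoms: none
Why: IBX oxidation converts secondary-tertiary 1,2-diols to alpha-ketols without C-C cleavage and leaves the tertiary alcohol and the alkene alone, so both C2' epimers converge on one ketol.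

Step 7
Reactants: 9 (2S,5S)-2-hydroxy-2-methyl-5-(prop-1-en-2-yl)cyclohexan-1-one; 5 (1S,2R,4R)-2,10-dibromo-1-(triethylsilyloxy)-p-menth-8-ene
Product: 11 (2S,5S,6R)-6-{2-[(1R,3R,4S)-3-bromo-4-methyl-4-(triethylsilyloxy)cyclohexyl]prop-2-en-1-yl}-2-hydroxy-2-methyl-5-(prop-1-en-2-yl)cyclohexan-1-one, via dilithio alkoxide-enolate 10 (not isolated)
Conditions: LiN(iPr)2 (2.2 equiv), THF, -78 to 0 °C; DMPU, then 5, -78 to -20 °C; aq NH4Cl
Reagents that add atoms: none
Why: Two equivalents of lithium amide give the chelated alkoxide-enolate 10, whose C3' carbon displaces the primary allylic bromide of 5 in an SN2 enolate allylation, the reaction type known for carvone enolates, for 3-substituted cyclohexanone enolates and for alpha-ketol dianions. No ring is closed. The new C3' stereocentre is controlled by the adjacent C4' isopropenyl group and the C1' methyl group, both on the top face, so the electrophile enters from the bottom face to give the trans, all-equatorial ketone, which is also the thermodynamic epimer, so that any cis isomer can be corrected with mild base. Regioselectivity is secured because C1' is quaternary and C3' is the only enolisable carbon, and because SN2 and SN2' attack on the 2-substituted allyl unit give the same product. Chemoselectivity between the two C-Br bonds rests on the ring bromide being secondary, equatorial, next to a quaternary carbon and without an antiperiplanar hydrogen, hence inert to substitution and elimination at low temperature. C-alkylation should win over O-alkylation because the tertiary lithium alkoxide is hindered and aggregated.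

Step 8
Reactants: 11 coupled ketol (see step 7)
Product: 12 (1S,2S,3R,4S)-3-{2-[(1R,3R,4S)-3-bromo-4-methyl-4-(triethylsilyloxy)cyclohexyl]prop-2-en-1-yl}-1-methyl-4-(prop-1-en-2-yl)cyclohexane-1,2-diol
Conditions: NaBH4, MeOH, -20 to 0 °C
Reagents that add atoms: none
Why: In this borohydride reduction of a cyclohexanone by axial attack, the axial C1' methyl group blocks the top face, so hydride enters from the bottom face and forms the equatorial C2' alcohol, trans to both the C1' hydroxyl and the C3' side chain, while the ring bromide is untouched.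

Step 9
Reactants: 12 diol silyl ether (see step 8)
Product: 13 target, (1S,2S,3R,4S)-3-{2-[(1R,3R,4S)-3-bromo-4-hydroxy-4-methylcyclohexyl]prop-2-en-1-yl}-1-methyl-4-(prop-1-en-2-yl)cyclohexane-1,2-diol
Conditions: HF·pyridine, pyridine, THF, 0 °C to rt
Reagents that add atoms: none
Why: Fluoride-mediated cleavage of the tertiary triethylsilyl ether under non-basic conditions frees the C1 alcohol without risk of a base-induced semipinacol ring contraction of the cis-bromohydrin.

Compound list
1 | (1S,2S,4R)-limonene-1,2-diol | C=C(C)[C@@H]1CC[C@](C)(O)[C@@H](O)C1 | starting material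
2 | (1S,2S,4R)-2-(chloromethanesulfonyloxy)-p-menth-8-en-1-ol | C=C(C)[C@@H]1CC[C@](C)(O)[C@@H](OS(=O)(=O)CCl)C1 | intermediate
3 | (1S,2S,4R)-2-(chloromethanesulfonyloxy)-1-(triethylsilyloxy)-p-menth-8-ene | C=C(C)[C@@H]1CC[C@](C)(O[Si](CC)(CC)CC)[C@@H](OS(=O)(=O)CCl)C1 | intermediate
4 | (1S,2S,4R)-10-chloro-2-(chloromethanesulfonyloxy)-1-(triethylsilyloxy)-p-menth-8-ene | C=C(CCl)[C@@H]1CC[C@](C)(O[Si](CC)(CC)CC)[C@@H](OS(=O)(=O)CCl)C1 | intermediate
5 | (1S,2R,4R)-2,10-dibromo-1-(triethylsilyloxy)-p-menth-8-ene | C=C(CBr)[C@@H]1CC[C@](C)(O[Si](CC)(CC)CC)[C@H](Br)C1 | intermediate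
6 | (S)-(+)-carvone | CC1=CC[C@@H](CC1=O)C(C)=C | starting material
7 | (1S,4S,6S)-1-methyl-4-(prop-1-en-2-yl)-7-oxabicyclo[4.1.0]heptan-2-one | C1[C@@H](C(=C)C)C[C@@H]2O[C@]2(C)C1=O | intermediate
8 | (1S,4S)-p-menth-8-ene-1,2-diol, both C2' epimers (C2' left open in the SMILES) | C1[C@@H](C(=C)C)CC[C@](C)(O)C1O | intermediate
9 | (2S,5S)-2-hydroxy-2-methyl-5-(prop-1-en-2-yl)cyclohexan-1-one | C1[C@@H](C(=C)C)CC[C@](C)(O)C1=O | intermediate
10 | dilithio alkoxide-enolate of 9 | [Li+].[Li+].[O-]C1=C[C@@H](C(=C)C)CC[C@]1(C)[O-] | intermediate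
11 | coupled ketol, (2S,5S,6R) in ring B and (1R,3R,4S) in ring A, triethylsilyl ether | C=C(C[C@@H]1[C@@H](C(=C)C)CC[C@](C)(O)C1=O)[C@@H]1CC[C@](C)(O[Si](CC)(CC)CC)[C@H](Br)C1 | intermediate
12 | coupled trans-diol, triethylsilyl ether | C=C(C[C@@H]1[C@@H](C(=C)C)CC[C@](C)(O)[C@H]1O)[C@@H]1CC[C@](C)(O[Si](CC)(CC)CC)[C@H](Br)C1 | intermediate
13 | CNP0422107.2 | C=C(C[C@@H]1[C@@H](C(=C)C)CC[C@](C)(O)[C@H]1O)[C@@H]1CC[C@](C)(O)[C@H](Br)C1 | target

Total step count: 9. Longest linear sequence: 6 steps (steps 1 to 3 or steps 4 to 6, then steps 7 to 9).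

Steps most likely to fail

Step 3 (substitution at C2).
- What may go wrong: E2 loss of the axial sulfonate toward C3, sluggish attack beside the quaternary C1 at the temperature this sulfonate needs, or participation of the silyloxy oxygen that erodes the inversion.
- Fallback: it sets out from 1 and comes back at 5. It separates the two substitutions and moves the critical one to a triflate that reacts at or below room temperature, before any allylic halide is present. Et3SiOTf (excess) and 2,6-lutidine convert 1 to the bis(triethylsilyl) ether F1. PPTS in MeOH at 0 °C frees the less hindered secondary hydroxyl to give the tertiary silyl ether alcohol F2. Tf2O and pyridine at -20 °C give the C2 triflate F3. Bu4NBr in toluene at 0 °C to rt gives the inverted equatorial bromide F4. Ca(OCl)2 with CO2 gives the allylic chloride F5, and LiBr in acetone at rt gives 5.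

Step 7 (fragment union).
- What may go wrong: proton exchange between the product ketone and the dianion leading to over-alkylation, competing O-alkylation of the alkoxide, or low reactivity of the aggregated dianion.
- Fallback: it sets out from 6 and 5 and comes back at 11. The union is moved to the cross-conjugated kinetic enolate of carvone itself, and the oxygen pattern of ring B is installed afterwards. LiN(iPr)2 in THF at -78 °C followed by 5 gives the trans-alkylated carvone F6. H2O2 and NaOH in MeOH give the epoxy ketone F7, with the oxirane anti to the isopropenyl group. LiAlH4 in THF at 0 °C to rt gives the coupled diol F8 as C2' epimers; the hindered equatorial ring bromide is expected to be reduced far more slowly than the epoxide is opened. IBX in DMSO then gives 11.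

Step 2 (allylic chlorination).
- What may go wrong: proton loss from C4 instead of the methyl group, addition of HOCl across the alkene, or partial desilylation in the aqueous medium.
- Fallback: it sets out from 3 and comes back at 5, replacing electrophilic chlorination by allylic oxidation. SeO2 (cat.) and t-BuOOH in CH2Cl2 give the C10 allylic alcohol F9. MsCl and Et3N at -20 °C give the allylic mesylate F10. LiBr in 2-butanone at 70 °C displaces both sulfonates to give 5.

Further compounds
F1 | step 3 | (1S,2S,4R)-1,2-bis(triethylsilyloxy)-p-menth-8-ene | C=C(C)[C@@H]1CC[C@](C)(O[Si](CC)(CC)CC)[C@@H](O[Si](CC)(CC)CC)C1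
F2 | step 3 | (1S,2S,4R)-1-(triethylsilyloxy)-p-menth-8-en-2-ol | C=C(C)[C@@H]1CC[C@](C)(O[Si](CC)(CC)CC)[C@@H](O)C1
F3 | step 3 | (1S,2S,4R)-1-(triethylsilyloxy)-p-menth-8-en-2-yl trifluoromethanesulfonate | C=C(C)[C@@H]1CC[C@](C)(O[Si](CC)(CC)CC)[C@@H](OS(=O)(=O)C(F)(F)F)C1
F4 | step 3 | (1S,2R,4R)-2-bromo-1-(triethylsilyloxy)-p-menth-8-ene | C=C(C)[C@@H]1CC[C@](C)(O[Si](CC)(CC)CC)[C@H](Br)C1
F5 | step 3 | (1S,2R,4R)-2-bromo-10-chloro-1-(triethylsilyloxy)-p-menth-8-ene | C=C(CCl)[C@@H]1CC[C@](C)(O[Si](CC)(CC)CC)[C@H](Br)C1
F6 | step 7 | trans-C3'-alkylated (S)-carvone carrying ring A as bromo silyl ether | C=C(C[C@@H]1[C@@H](C(=C)C)CC=C(C)C1=O)[C@@H]1CC[C@](C)(O[Si](CC)(CC)CC)[C@H](Br)C1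
F7 | step 7 | 1',6'-epoxy ketone of F6, oxirane trans to the isopropenyl group | C=C(C[C@@H]1[C@@H](C(=C)C)C[C@@H]2O[C@]2(C)C1=O)[C@@H]1CC[C@](C)(O[Si](CC)(CC)CC)[C@H](Br)C1
F8 | step 7 | coupled 1',2'-diol, both C2' epimers (C2' left open) | C=C(C[C@@H]1[C@@H](C(=C)C)CC[C@](C)(O)C1O)[C@@H]1CC[C@](C)(O[Si](CC)(CC)CC)[C@H](Br)C1
F9 | step 2 | (1S,2S,4R)-2-(chloromethanesulfonyloxy)-1-(triethylsilyloxy)-p-menth-8-en-10-ol | C=C(CO)[C@@H]1CC[C@](C)(O[Si](CC)(CC)CC)[C@@H](OS(=O)(=O)CCl)C1
F10 | step 2 | C10 methanesulfonate of F9 | C=C(COS(C)(=O)=O)[C@@H]1CC[C@](C)(O[Si](CC)(CC)CC)[C@@H](OS(=O)(=O)CCl)C1
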